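Assumption: atoms are numbered as in the kazusamycin family (C1 = carboxyl carbon, C19 = alkene carbon on the lactone), and compounds 1, 3, 7, 15, 28 and 32 are bought.

## Retrosynthetic overview

1. C11–C12: one-pot hydroboration/Suzuki union of west enyne-lactone 40 with east vinyl iodide 27, then C8 oxidation and desilylation.
2. C8–C9 (key step): electroreductive Pd/In-catalysed propargylation of aldehyde 14 with mesylate 21; C9 is set by chirality transfer from glyceraldehyde, and the methyl alkyne then becomes the (E)-vinyl iodide.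
3. Aldehyde 14: C6–C7 by Marshall allenylzinc propargylation of aldehyde 6 with butynol mesylate 8 (alkyne later cut to the C8 aldehyde); C3–C4 by Negishi coupling of a Roche-type zinc reagent with an enol triflate.
4. West: C17–C18 Stille coupling of (Z)-vinyl iodide 31 (Stork–Zhao olefination; C15 from bromo alcohol 28) with stannyl lactone 39, whose two stereocentres come from an indium-mediated Marshall propargylation with 8.
5. Ring order: the only ring, the δ-lactone, is closed early (step 23) by carboxylation, semi-hydrogenation and lactonisation of the second Marshall adduct.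

## Route

Step 1
Reactants: 1 tert-butyl 3-oxobutanoate
Product: 2 tert-butyl (2E)-3-{[(trifluoromethyl)sulfonyl]oxy}but-2-enoate
Conditions: Tf2O, aq. Me4NOH, hexane, 5 °C
Reagents that add atoms: trifluoromethanesulfonic anhydride, O=S(=O)(OS(=O)(=O)C(F)(F)F)C(F)(F)F
Why: Stereoselective enol triflation of a β-keto ester, in which the non-chelated tetramethylammonium enolate is O-sulfonylated to the (E)-enol triflate, fixing the later C2=C3 geometry.

Step 2
Reactants: 3 methyl (2S)-3-bromo-2-methylpropanoate; 2 tert-butyl (2E)-3-{[(trifluoromethyl)sulfonyl]oxy}but-2-enoate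
Product: 5 1-tert-butyl 6-methyl (2E,5R)-3,5-dimethylhex-2-enedioate, via alkylzinc bromide 4 (not isolated)
Conditions: Zn, LiCl, THF, 45 °C; then 2, Pd(PPh3)4 (3 mol%), THF, rt
Reagents that add atoms: none
Why: Zinc insertion into the primary C–Br bond leaves the adjacent stereocentre (future C5, bought in 3) untouched, and Negishi coupling with the enol triflate forms C3–C4 with retention of the E geometry.

Step 3
Reactants: 5 1-tert-butyl 6-methyl (2E,5R)-3,5-dimethylhex-2-enedioate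
Product: 6 tert-butyl (2E,5R)-3,5-dimethyl-6-oxohex-2-enoate
Conditions: i-Bu2AlH (1.05 equiv), CH2Cl2, −78 °C; aq. potassium sodium tartrate
Reagents that add atoms: none
Why: Low-temperature half-reduction, in which the saturated methyl ester gives a stable aluminium hemiacetal while the conjugated, β,β-disubstituted tert-butyl ester is too hindered and deactivated to react.

Step 4
Reactants: 7 (2R)-but-3-yn-2-ol
Product: 8 (2R)-but-3-yn-2-yl methanesulfonate
Conditions: MsCl, Et3N, CH2Cl2, −78 °C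
Reagents that add atoms: methanesulfonyl chloride, CS(=O)(=O)Cl
Why: Standard O-sulfonylation with retention at carbon, giving the propargylic electrophile for chirality transfer.

Step 5
Reactants: 6 tert-butyl (2E,5R)-3,5-dimethyl-6-oxohex-2-enoate; 8 (2R)-but-3-yn-2-yl methanesulfonate
Product: 10 tert-butyl (2E,5R,6R,7S)-6-hydroxy-3,5,7-trimethylnon-2-en-8-ynoate, via allenylzinc reagent 9 (not isolated)
Conditions: Pd(OAc)2 (5 mol%), PPh3 (5 mol%), Et2Zn (3 equiv), THF, −78 → −20 °C; aq. NH4Cl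
Reagents that add atoms: none
Why: Marshall allenylzinc propargylation, in which zerovalent palladium opens 8 by anti SN2′, Et2Zn transmetalates with retention (the PdEt2 left behind loses ethene and ethane and returns zerovalent palladium), and the closed six-membered syn SE2′ addition gives the anti C6/C7 pair with absolute sense transferred from the butynol centre (net inversion), reagent control overriding the weak facial bias of 6, so the anti,anti triad C5–C7 follows from pairing (R)-6 with (R)-8.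

Step 6
Reactants: 10 tert-butyl (2E,5R,6R,7S)-6-hydroxy-3,5,7-trimethylnon-2-en-8-ynoate
Product: 11 tert-butyl (2E,5R,6R,7S)-3,5,7-trimethyl-6-[(triethylsilyl)oxy]non-2-en-8-ynoate
Conditions: TESOTf (1.1 equiv), 2,6-lutidine, CH2Cl2, −78 °C
Reagents that add atoms: triethylsilyl trifluoromethanesulfonate, CC[Si](CC)(CC)OS(=O)(=O)C(F)(F)F
Why: Silylation of the hindered secondary alcohol is fast at −78 °C, where the tert-butyl ester is not yet attacked by the silyl triflate.

Step 7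
Reactants: 11 tert-butyl (2E,5R,6R,7S)-3,5,7-trimethyl-6-[(triethylsilyl)oxy]non-2-en-8-ynoate
Product: 12 tert-butyl (2E,5R,6R,7S)-3,5,7-trimethyl-6-[(triethylsilyl)oxy]nona-2,8-dienoate
Conditions: H2 (1 atm), Pd/CaCO3 poisoned by Pb(OAc)2, quinoline, EtOAc, rt
Reagents that add atoms: none
Why: Lindlar semi-hydrogenation stops at the terminal alkene and leaves the trisubstituted enoate alone.

Step 8
Reactants: 12 tert-butyl (2E,5R,6R,7S)-3,5,7-trimethyl-6-[(triethylsilyl)oxy]nona-2,8-dienoate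
Product: 14 tert-butyl (2E,5R,6R,7R)-3,5,7-trimethyl-8-oxo-6-[(triethylsilyl)oxy]oct-2-enoate, via ozonide 13 (not isolated)
Conditions: O3, CH2Cl2, −78 °C (Sudan Red 7B end point); then PPh3, −78 °C → rt
Reagents that add atoms: ozone, [O-][O+]=O
Why: Chemoselective ozonolysis, since the electron-rich vinyl group reacts far faster than the electron-poor trisubstituted enoate, and neutral reduction of the ozonide gives the α-methyl aldehyde without epimerisation.

Step 9
Reactants: 15 (4S)-2,2-dimethyl-1,3-dioxolane-4-carbaldehyde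
Product: 16 (4R)-4-ethynyl-2,2-dimethyl-1,3-dioxolane
Conditions: dimethyl (1-diazo-2-oxopropyl)phosphonate, K2CO3, MeOH, 0 °C → rt
Reagents that add atoms: dimethyl (1-diazo-2-oxopropyl)phosphonate, COP(=O)(OC)C(=[N+]=[N-])C(C)=O
Why: Ohira–Bestmann (Seyferth–Gilbert) homologation proceeds under mild carbonate conditions that do not epimerise the α-alkoxy aldehyde (the descriptor changes only because priorities change).

Step 10
Reactants: 16 (4R)-4-ethynyl-2,2-dimethyl-1,3-dioxolane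
Product: 18 (4R)-2,2-dimethyl-4-(prop-1-yn-1-yl)-1,3-dioxolane, via lithium acetylide 17 (not isolated)
Conditions: n-BuLi, THF, −78 °C; then MeI, −78 °C → rt
Reagents that add atoms: iodomethane, CI
Why: Acetylide alkylation installs the future C11 methyl and does not touch the stereocentre.

Step 11
Reactants: 18 (4R)-2,2-dimethyl-4-(prop-1-yn-1-yl)-1,3-dioxolane
Product: 19 (2R)-pent-3-yne-1,2-diol
Conditions: Amberlyst-15, MeOH, rt
Reagents that add atoms: none
Why: Acid-catalysed transacetalisation removes the acetonide without ionising the propargylic C–O bond.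

Step 12
Reactants: 19 (2R)-pent-3-yne-1,2-diol
Product: 20 (2R)-1-{[tert-butyl(dimethyl)silyl]oxy}pent-3-yn-2-ol
Conditions: TBSCl (1.05 equiv), imidazole, CH2Cl2, −20 °C
Reagents that add atoms: tert-butyldimethylsilyl chloride, CC(C)(C)[Si](C)(C)Cl
Why: Sterically controlled silylation of the primary hydroxyl of a 1,2-diol.

Step 13
Reactants: 20 (2R)-1-{[tert-butyl(dimethyl)silyl]oxy}pent-3-yn-2-ol
Product: 21 (2R)-1-{[tert-butyl(dimethyl)silyl]oxy}pent-3-yn-2-yl methanesulfonate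
Conditions: MsCl, Et3N, CH2Cl2, −78 °C
Reagents that add atoms: methanesulfonyl chloride, CS(=O)(=O)Cl
Why: O-sulfonylation with retention gives the enantiopure propargylic electrophile that carries the future C9, its CH2O arm and C10–C11.

Step 14
Reactants: 14 tert-butyl (2E,5R,6R,7R)-3,5,7-trimethyl-8-oxo-6-[(triethylsilyl)oxy]oct-2-enoate; 21 (2R)-1-{[tert-butyl(dimethyl)silyl]oxy}pent-3-yn-2-yl methanesulfonate
Product: 23 tert-butyl (2E,5R,6R,7S,8R,9S)-9-({[tert-butyl(dimethyl)silyl]oxy}methyl)-8-hydroxy-3,5,7-trimethyl-6-[(triethylsilyl)oxy]dodec-2-en-10-ynoate, via allenylindium reagent 22 (not isolated)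
Conditions: Pd(OAc)2 (5 mol%), PPh3 (5 mol%), InBr3 (10 mol%), Bu4NBr (0.1 M), THF–DMPU 3:1, undivided cell, Al anode, carbon-felt cathode, constant current 5 mA, 2.2 F/mol, rt; aq. NH4Cl
Reagents that add atoms: none
Why: Proposed new method: an electroreductive palladium/indium co-catalysed SE2′ propargylation in which zerovalent palladium opens 21 by anti SN2′ to an allenylpalladium mesylate, cathodically regenerated monovalent indium (from catalytic InBr3, electrons supplied by the sacrificial Al anode, whose trivalent aluminium takes over the product alkoxide) captures it by oxidative transmetalation with retention to give axially chiral 22, and 22 adds to 14 through a closed six-membered syn SE2′ transition state, so C9 is fixed by the glyceraldehyde-derived centre (net inversion) and C8/C9 come out anti, while any C8 epimer converges at step 26; the closest known reactions are the Marshall Pd/InI propargylation with stoichiometric InI and the electrochemical regeneration of low-valent indium for Barbier-type allylation.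

Step 15
Reactants: 23 tert-butyl (2E,5R,6R,7S,8R,9S)-9-({[tert-butyl(dimethyl)silyl]oxy}methyl)-8-hydroxy-3,5,7-trimethyl-6-[(triethylsilyl)oxy]dodec-2-en-10-ynoate
Product: 25 tert-butyl (2E,5R,6R,7S,8R,9S,10E)-9-({[tert-butyl(dimethyl)silyl]oxy}methyl)-8-hydroxy-11-iodo-3,5,7-trimethyl-6-[(triethylsilyl)oxy]dodeca-2,10-dienoate, via vinylstannane 24 (not isolated)
Conditions: Bu3SnH (1.3 equiv), PdCl2(PPh3)2 (3 mol%), THF, 0 °C; then I2, CH2Cl2, 0 °C
Reagents that add atoms: iodine, II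
Why: Palladium-catalysed syn hydrostannation places tin on the less hindered methyl-bearing alkyne carbon (distal to the branched C9), and iododestannylation with retention gives the (E)-trisubstituted vinyl iodide; the minor regioisomer is removed here.

Step 16
Reactants: 25 tert-butyl (2E,5R,6R,7S,8R,9S,10E)-9-({[tert-butyl(dimethyl)silyl]oxy}methyl)-8-hydroxy-11-iodo-3,5,7-trimethyl-6-[(triethylsilyl)oxy]dodeca-2,10-dienoate
Product: 27 (2E,5R,6R,7S,8R,9S,10E)-9-({[tert-butyl(dimethyl)silyl]oxy}methyl)-8-hydroxy-11-iodo-3,5,7-trimethyl-6-[(triethylsilyl)oxy]dodeca-2,10-dienoic acid, via bis(trimethylsilyl) derivative 26 (not isolated)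
Conditions: TMSOTf (3 equiv), 2,6-lutidine, CH2Cl2, 0 °C → rt; then K2CO3, MeOH, 0 °C; citric acid work-up
Reagents that add atoms: none
Why: Silyl triflate-mediated tert-butyl ester cleavage (loss of isobutene) is done here, before the ketone, the lactone and the acid-labile dienyl C–O bond exist, and mild methanolysis then removes the labile TMS ester and C8 TMS ether while the TES and TBS ethers stay.

Step 17
Reactants: 28 (2R)-3-bromo-2-methylpropan-1-ol
Product: 29 (2S)-2-methylpent-4-yn-1-ol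
Conditions: LiC≡CH·H2NCH2CH2NH2 (2.5 equiv), DMSO, 5 °C → rt
Reagents that add atoms: lithium acetylide–ethylenediamine complex, [Li+].[C-]#C.NCCN
Why: SN2 alkynylation of the primary bromide outpaces four-membered ring closure of the alkoxide, and the stereocentre (future C15, bought in 28) is not involved.

Step 18
Reactants: 29 (2S)-2-methylpent-4-yn-1-ol
Product: 30 (2S)-2-methylpent-4-ynal
Conditions: Dess–Martin periodinane, NaHCO3, CH2Cl2, 0 °C
Reagents that add atoms: none
Why: Buffered Dess–Martin oxidation gives the volatile α-methyl aldehyde without epimerisation, and it is used at once in solution.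

Step 19
Reactants: 30 (2S)-2-methylpent-4-ynal
Product: 31 (4S,5Z)-6-iodo-4-methylhept-5-en-1-yne
Conditions: Ph3P(Et)I, n-BuLi, THF, rt; I2, −78 °C; NaN(SiMe3)2, −78 → −20 °C; then 30, −78 °C
Reagents that add atoms: ethyltriphenylphosphonium iodide, CC[P+](c1ccccc1)(c1ccccc1)c1ccccc1.[I-]; iodine, II
Why: Stork–Zhao olefination, in which the non-stabilised α-iodo ylide reacts under kinetic control to give the (Z)-2-iodoalk-2-ene, placing iodine (later C18) cis to C15 as the 16Z alkene requires.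

Step 20
Reactants: 32 (2E)-3-(tributylstannyl)prop-2-en-1-ol
Product: 33 (2E)-3-(tributylstannyl)prop-2-enal
Conditions: MnO2, CH2Cl2, rt
Reagents that add atoms: none
Why: Allylic oxidation with MnO2 is neutral and leaves the vinylstannane and its E geometry intact.

Step 21
Reactants: 33 (2E)-3-(tributylstannyl)prop-2-enal; 8 (2R)-but-3-yn-2-yl methanesulfonate
Product: 35 (1E,3S,4S)-4-methyl-1-(tributylstannyl)hex-1-en-5-yn-3-ol, via allenylindium reagent 34 (not isolated)
Conditions: Pd(OAc)2 (5 mol%), PPh3 (5 mol%), InI (1.4 equiv), THF–DMPU 3:1, 0 °C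
Reagents that add atoms: none
Why: Marshall indium propargylation (indium is chosen over zinc because the aldehyde is conjugated), in which zerovalent palladium opens 8 by anti SN2′, InI takes over the allenyl group by oxidative transmetalation with retention and the closed syn SE2′ addition sets both lactone stereocentres anti (the future trans-lactone) with absolute sense from (R)-8, the vinylstannane being a spectator because transmetalation to InI is much faster than Stille transfer at 0 °C without copper or fluoride.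

Step 22
Reactants: 35 (1E,3S,4S)-4-methyl-1-(tributylstannyl)hex-1-en-5-yn-3-ol
Product: 37 (4S,5S,6E)-5-hydroxy-4-methyl-7-(tributylstannyl)hept-6-en-2-ynoic acid, via bis(bromomagnesium) alkoxide acetylide 36 (not isolated)
Conditions: EtMgBr (2.2 equiv), THF, 0 °C → rt; then CO2 (1 atm), −20 °C → rt; aq. NaH2PO4
Reagents that add atoms: carbon dioxide, O=C=O
Why: Carboxylation of the alkynyl Grignard (the vinylstannane is inert to EtMgBr, unlike to alkyllithiums), with the alkoxide carbonate reverting on work-up.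

Step 23
Reactants: 37 (4S,5S,6E)-5-hydroxy-4-methyl-7-(tributylstannyl)hept-6-en-2-ynoic acid
Product: 39 (5S,6S)-5-methyl-6-[(E)-2-(tributylstannyl)ethenyl]-5,6-dihydro-2H-pyran-2-one, via (Z)-hydroxy acid 38 (not isolated)
Conditions: H2 (1 atm), Pd/CaCO3 poisoned by Pb(OAc)2, quinoline, EtOAc, rt; then PPTS (cat.), CH2Cl2, rt
Reagents that add atoms: none
Why: Lindlar semi-hydrogenation gives the (Z)-enoic acid, whose δ-hydroxyl lactonises to close the only ring with both stereocentres untouched.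

Step 24
Reactants: 31 (4S,5Z)-6-iodo-4-methylhept-5-en-1-yne; 39 (5S,6S)-5-methyl-6-[(E)-2-(tributylstannyl)ethenyl]-5,6-dihydro-2H-pyran-2-one
Product: 40 (5S,6R)-6-[(1E,3Z,5S)-3,5-dimethylocta-1,3-dien-7-yn-1-yl]-5-methyl-5,6-dihydro-2H-pyran-2-one
Conditions: Pd2(dba)3 (5 mol%), AsPh3 (20 mol%), NMP, rt, dark
Reagents that add atoms: none
Why: Copper-free, base-free Stille coupling forms C17–C18 with retention of both alkene geometries, leaves the terminal alkyne alone and is fast enough at rt that the allylic lactone C–O bond is not ionised.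

Step 25
Reactants: 40 (5S,6R)-6-[(1E,3Z,5S)-3,5-dimethylocta-1,3-dien-7-yn-1-yl]-5-methyl-5,6-dihydro-2H-pyran-2-one; 27 (2E,5R,6R,7S,8R,9S,10E)-9-({[tert-butyl(dimethyl)silyl]oxy}methyl)-8-hydroxy-11-iodo-3,5,7-trimethyl-6-[(triethylsilyl)oxy]dodeca-2,10-dienoic acid
Product: 42 (2E,5R,6R,7S,8R,9S,10E,12E,15S,16Z,18E)-9-({[tert-butyl(dimethyl)silyl]oxy}methyl)-8-hydroxy-3,5,7,11,15,17-hexamethyl-19-[(2R,3S)-3-methyl-6-oxo-3,6-dihydro-2H-pyran-2-yl]-6-[(triethylsilyl)oxy]nonadeca-2,10,12,16,18-pentaenoic acid, via alkenyl dicyclohexylborane 41 (not isolated)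
Conditions: Cy2BH (1.2 equiv), THF, 0 °C; then 27, Pd(PPh3)4 (10 mol%), TlOEt, THF–H2O, rt
Reagents that add atoms: none
Why: Syn anti-Markovnikov hydroboration of the terminal alkyne by the bulky dialkylborane is much faster than attack on the trisubstituted or conjugated alkenes or the lactone, and TlOEt-accelerated Suzuki–Miyaura coupling then forms C11–C12 with retention at both alkenes while C8 is still a carbinol, so no epimerisable ketone sees base.

Step 26
Reactants: 42 (2E,5R,6R,7S,8R,9S,10E,12E,15S,16Z,18E)-9-({[tert-butyl(dimethyl)silyl]oxy}methyl)-8-hydroxy-3,5,7,11,15,17-hexamethyl-19-[(2R,3S)-3-methyl-6-oxo-3,6-dihydro-2H-pyran-2-yl]-6-[(triethylsilyl)oxy]nonadeca-2,10,12,16,18-pentaenoic acid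
Product: 43 (2E,5R,6R,7R,9S,10E,12E,15S,16Z,18E)-9-({[tert-butyl(dimethyl)silyl]oxy}methyl)-3,5,7,11,15,17-hexamethyl-19-[(2R,3S)-3-methyl-6-oxo-3,6-dihydro-2H-pyran-2-yl]-8-oxo-6-[(triethylsilyl)oxy]nonadeca-2,10,12,16,18-pentaenoic acid
Conditions: Dess–Martin periodinane, NaHCO3, CH2Cl2, 0 °C
Reagents that add atoms: none
Why: Buffered Dess–Martin oxidation of the only free hydroxyl gives the C8 ketone without epimerising C7 or the doubly activated C9, and both C8 epimers of 42 converge here.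

Step 27
Reactants: 43 (2E,5R,6R,7R,9S,10E,12E,15S,16Z,18E)-9-({[tert-butyl(dimethyl)silyl]oxy}methyl)-3,5,7,11,15,17-hexamethyl-19-[(2R,3S)-3-methyl-6-oxo-3,6-dihydro-2H-pyran-2-yl]-8-oxo-6-[(triethylsilyl)oxy]nonadeca-2,10,12,16,18-pentaenoic acid
Product: 44 (2E,5R,6R,7R,9S,10E,12E,15S,16Z,18E)-6-hydroxy-9-(hydroxymethyl)-3,5,7,11,15,17-hexamethyl-19-[(2R,3S)-3-methyl-6-oxo-3,6-dihydro-2H-pyran-2-yl]-8-oxononadeca-2,10,12,16,18-pentaenoic acid
Conditions: HF·pyridine, pyridine, THF, 0 °C → rt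
Reagents that add atoms: none
Why: Buffered acidic fluoride desilylation removes the secondary TES and primary TBS ethers without exposing the β-hydroxy ketone, the epimerisable C9 or the unsaturated lactone to base, and no stereocentre is changed.

## Compound list

1 | tert-butyl 3-oxobutanoate | CC(=O)CC(=O)OC(C)(C)C | starting material
2 | tert-butyl (2E)-3-{[(trifluoromethyl)sulfonyl]oxy}but-2-enoate | C/C(OS(=O)(=O)C(F)(F)F)=C\C(=O)OC(C)(C)C | intermediate
3 | methyl (2S)-3-bromo-2-methylpropanoate | COC(=O)[C@H](C)CBr | starting material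
4 | [(2S)-3-methoxy-2-methyl-3-oxopropyl]zinc bromide | COC(=O)[C@H](C)C[Zn]Br | intermediate
5 | 1-tert-butyl 6-methyl (2E,5R)-3,5-dimethylhex-2-enedioate | COC(=O)[C@H](C)C/C(C)=C/C(=O)OC(C)(C)C | intermediate
6 | tert-butyl (2E,5R)-3,5-dimethyl-6-oxohex-2-enoate | O=C[C@H](C)C/C(C)=C/C(=O)OC(C)(C)C | intermediate
7 | (2R)-but-3-yn-2-ol | C[C@@H](O)C#C | starting material
8 | (2R)-but-3-yn-2-yl methanesulfonate | C[C@@H](OS(C)(=O)=O)C#C | intermediate
9 | (aS)-buta-1,2-dien-1-ylzinc methanesulfonate | CC=[C@@]=C[Zn]OS(C)(=O)=O | intermediate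
10 | tert-butyl (2E,5R,6R,7S)-6-hydroxy-3,5,7-trimethylnon-2-en-8-ynoate | C#C[C@H](C)[C@H](O)[C@H](C)C/C(C)=C/C(=O)OC(C)(C)C | intermediate
11 | tert-butyl (2E,5R,6R,7S)-3,5,7-trimethyl-6-[(triethylsilyl)oxy]non-2-en-8-ynoate | C#C[C@H](C)[C@H](O[Si](CC)(CC)CC)[C@H](C)C/C(C)=C/C(=O)OC(C)(C)C | intermediate
12 | tert-butyl (2E,5R,6R,7S)-3,5,7-trimethyl-6-[(triethylsilyl)oxy]nona-2,8-dienoate | C=C[C@H](C)[C@H](O[Si](CC)(CC)CC)[C@H](C)C/C(C)=C/C(=O)OC(C)(C)C | intermediate
13 | tert-butyl (2E,5R,6R,7R)-3,5-dimethyl-6-[(triethylsilyl)oxy]-7-(1,2,4-trioxolan-3-yl)oct-2-enoate (epimers at the ozonide carbon) | C1(OOCO1)[C@H](C)[C@H](O[Si](CC)(CC)CC)[C@H](C)C/C(C)=C/C(=O)OC(C)(C)C | intermediate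
14 | tert-butyl (2E,5R,6R,7R)-3,5,7-trimethyl-8-oxo-6-[(triethylsilyl)oxy]oct-2-enoate | O=C[C@H](C)[C@H](O[Si](CC)(CC)CC)[C@H](C)C/C(C)=C/C(=O)OC(C)(C)C | intermediate
15 | (4S)-2,2-dimethyl-1,3-dioxolane-4-carbaldehyde | O=C[C@@H]1COC(C)(C)O1 | starting material
16 | (4R)-4-ethynyl-2,2-dimethyl-1,3-dioxolane | C#C[C@@H]1COC(C)(C)O1 | intermediate
17 | {[(4R)-2,2-dimethyl-1,3-dioxolan-4-yl]ethynyl}lithium | [Li]C#C[C@@H]1COC(C)(C)O1 | intermediate
18 | (4R)-2,2-dimethyl-4-(prop-1-yn-1-yl)-1,3-dioxolane | CC#C[C@@H]1COC(C)(C)O1 | intermediate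
19 | (2R)-pent-3-yne-1,2-diol | CC#C[C@H](CO)O | intermediate
20 | (2R)-1-{[tert-butyl(dimethyl)silyl]oxy}pent-3-yn-2-ol | CC#C[C@H](CO[Si](C)(C)C(C)(C)C)O | intermediate
21 | (2R)-1-{[tert-butyl(dimethyl)silyl]oxy}pent-3-yn-2-yl methanesulfonate | CC#C[C@H](CO[Si](C)(C)C(C)(C)C)OS(C)(=O)=O | intermediate
22 | (aR)-(5-{[tert-butyl(dimethyl)silyl]oxy}penta-2,3-dien-2-yl)indium bromide methanesulfonate | CC([In](Br)OS(C)(=O)=O)=[C@@]=CCO[Si](C)(C)C(C)(C)C | intermediate
23 | tert-butyl (2E,5R,6R,7S,8R,9S)-9-({[tert-butyl(dimethyl)silyl]oxy}methyl)-8-hydroxy-3,5,7-trimethyl-6-[(triethylsilyl)oxy]dodec-2-en-10-ynoate | CC#C[C@@H](CO[Si](C)(C)C(C)(C)C)[C@@H](O)[C@H](C)[C@H](O[Si](CC)(CC)CC)[C@H](C)C/C(C)=C/C(=O)OC(C)(C)C | intermediate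
24 | tert-butyl (2E,5R,6R,7S,8R,9S,10E)-9-({[tert-butyl(dimethyl)silyl]oxy}methyl)-8-hydroxy-3,5,7-trimethyl-11-(tributylstannyl)-6-[(triethylsilyl)oxy]dodeca-2,10-dienoate | CCCC[Sn](CCCC)(CCCC)/C(C)=C/[C@@H](CO[Si](C)(C)C(C)(C)C)[C@@H](O)[C@H](C)[C@H](O[Si](CC)(CC)CC)[C@H](C)C/C(C)=C/C(=O)OC(C)(C)C | intermediate
25 | tert-butyl (2E,5R,6R,7S,8R,9S,10E)-9-({[tert-butyl(dimethyl)silyl]oxy}methyl)-8-hydroxy-11-iodo-3,5,7-trimethyl-6-[(triethylsilyl)oxy]dodeca-2,10-dienoate | I/C(C)=C/[C@@H](CO[Si](C)(C)C(C)(C)C)[C@@H](O)[C@H](C)[C@H](O[Si](CC)(CC)CC)[C@H](C)C/C(C)=C/C(=O)OC(C)(C)C | intermediate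
26 | trimethylsilyl (2E,5R,6R,7R,8R,9S,10E)-9-({[tert-butyl(dimethyl)silyl]oxy}methyl)-11-iodo-3,5,7-trimethyl-6-[(triethylsilyl)oxy]-8-[(trimethylsilyl)oxy]dodeca-2,10-dienoate | I/C(C)=C/[C@@H](CO[Si](C)(C)C(C)(C)C)[C@@H](O[Si](C)(C)C)[C@H](C)[C@H](O[Si](CC)(CC)CC)[C@H](C)C/C(C)=C/C(=O)O[Si](C)(C)C | intermediate
27 | (2E,5R,6R,7S,8R,9S,10E)-9-({[tert-butyl(dimethyl)silyl]oxy}methyl)-8-hydroxy-11-iodo-3,5,7-trimethyl-6-[(triethylsilyl)oxy]dodeca-2,10-dienoic acid | I/C(C)=C/[C@@H](CO[Si](C)(C)C(C)(C)C)[C@@H](O)[C@H](C)[C@H](O[Si](CC)(CC)CC)[C@H](C)C/C(C)=C/C(=O)O | intermediate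
28 | (2R)-3-bromo-2-methylpropan-1-ol | OC[C@@H](C)CBr | starting material
29 | (2S)-2-methylpent-4-yn-1-ol | OC[C@@H](C)CC#C | intermediate
30 | (2S)-2-methylpent-4-ynal | O=C[C@@H](C)CC#C | intermediate
31 | (4S,5Z)-6-iodo-4-methylhept-5-en-1-yne | CC(=C/[C@@H](C)CC#C)/I | intermediate
32 | (2E)-3-(tributylstannyl)prop-2-en-1-ol | CCCC[Sn](CCCC)(CCCC)/C=C/CO | starting material
33 | (2E)-3-(tributylstannyl)prop-2-enal | CCCC[Sn](CCCC)(CCCC)/C=C/C=O | intermediate
34 | (aS)-buta-1,2-dien-1-ylindium iodide methanesulfonate | CC=[C@@]=C[In](I)OS(C)(=O)=O | intermediate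
35 | (1E,3S,4S)-4-methyl-1-(tributylstannyl)hex-1-en-5-yn-3-ol | CCCC[Sn](CCCC)(CCCC)/C=C/[C@@H](O)[C@@H](C)C#C | intermediate
36 | bis(bromomagnesium) salt of 35 (alkoxide and acetylide) | CCCC[Sn](CCCC)(CCCC)/C=C/[C@@H](O[Mg]Br)[C@@H](C)C#C[Mg]Br | intermediate
37 | (4S,5S,6E)-5-hydroxy-4-methyl-7-(tributylstannyl)hept-6-en-2-ynoic acid | CCCC[Sn](CCCC)(CCCC)/C=C/[C@@H](O)[C@@H](C)C#CC(=O)O | intermediate
38 | (2Z,4S,5S,6E)-5-hydroxy-4-methyl-7-(tributylstannyl)hepta-2,6-dienoic acid | CCCC[Sn](CCCC)(CCCC)/C=C/[C@@H](O)[C@@H](C)/C=C\C(=O)O | intermediate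
39 | (5S,6S)-5-methyl-6-[(E)-2-(tributylstannyl)ethenyl]-5,6-dihydro-2H-pyran-2-one | CCCC[Sn](CCCC)(CCCC)/C=C/[C@H]1OC(=O)C=C[C@@H]1C | intermediate
40 | (5S,6R)-6-[(1E,3Z,5S)-3,5-dimethylocta-1,3-dien-7-yn-1-yl]-5-methyl-5,6-dihydro-2H-pyran-2-one | CC(=C/[C@@H](C)CC#C)/C=C/[C@H]1OC(=O)C=C[C@@H]1C | intermediate
41 | (5S,6R)-6-[(1E,3Z,5S,7E)-8-(dicyclohexylboranyl)-3,5-dimethylocta-1,3,7-trien-1-yl]-5-methyl-5,6-dihydro-2H-pyran-2-one | CC(=C/[C@@H](C)C/C=C/B(C1CCCCC1)C1CCCCC1)/C=C/[C@H]1OC(=O)C=C[C@@H]1C | intermediate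
42 | (2E,5R,6R,7S,8R,9S,10E,12E,15S,16Z,18E)-9-({[tert-butyl(dimethyl)silyl]oxy}methyl)-8-hydroxy-3,5,7,11,15,17-hexamethyl-19-[(2R,3S)-3-methyl-6-oxo-3,6-dihydro-2H-pyran-2-yl]-6-[(triethylsilyl)oxy]nonadeca-2,10,12,16,18-pentaenoic acid | CC(=C/[C@@H](C)C/C=C/C(C)=C/[C@@H](CO[Si](C)(C)C(C)(C)C)[C@@H](O)[C@H](C)[C@H](O[Si](CC)(CC)CC)[C@H](C)C/C(C)=C/C(=O)O)/C=C/[C@H]1OC(=O)C=C[C@@H]1C | intermediate
43 | (2E,5R,6R,7R,9S,10E,12E,15S,16Z,18E)-9-({[tert-butyl(dimethyl)silyl]oxy}methyl)-3,5,7,11,15,17-hexamethyl-19-[(2R,3S)-3-methyl-6-oxo-3,6-dihydro-2H-pyran-2-yl]-8-oxo-6-[(triethylsilyl)oxy]nonadeca-2,10,12,16,18-pentaenoic acid | CC(=C/[C@@H](C)C/C=C/C(C)=C/[C@@H](CO[Si](C)(C)C(C)(C)C)C(=O)[C@H](C)[C@H](O[Si](CC)(CC)CC)[C@H](C)C/C(C)=C/C(=O)O)/C=C/[C@H]1OC(=O)C=C[C@@H]1C | intermediate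
44 | (2E,5R,6R,7R,9S,10E,12E,15S,16Z,18E)-6-hydroxy-9-(hydroxymethyl)-3,5,7,11,15,17-hexamethyl-19-[(2R,3S)-3-methyl-6-oxo-3,6-dihydro-2H-pyran-2-yl]-8-oxononadeca-2,10,12,16,18-pentaenoic acid (CNP0298860.3) | CC(=C/[C@@H](C)C/C=C/C(C)=C/[C@@H](CO)C(=O)[C@H](C)[C@H](O)[C@H](C)C/C(C)=C/C(=O)O)/C=C/[C@H]1OC(=O)C=C[C@@H]1C | target

## Step count and risks

Total step count: 27.
Longest linear sequence: 13 steps from 1 to 44 (steps 1, 2, 3, 5, 6, 7, 8, 14, 15, 16, 25, 26, 27).

The three steps most likely to fail: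

1. Step 14 (the proposed new electroreductive propargylation). Indium turnover at the cathode or erosion of the allenyl axis under electrolysis may fail. The fallback sets out from 14 and 21 and comes back at 23. It drops the electrolysis and uses the established stoichiometric Marshall indium protocol of step 21: Pd(OAc)2 and PPh3 (5 mol% each) with InI (1.4 equiv) in THF–DMPU at 0 °C convert 21 into (aR)-(5-{[tert-butyl(dimethyl)silyl]oxy}penta-2,3-dien-2-yl)indium iodide methanesulfonate F1, which adds to 14 in the same syn SE2′ sense to give 23.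

2. Step 19 (Stork–Zhao olefination). Yields of the iodo-ylide reaction are often low and the Z:E ratio can erode. The fallback sets out from 30 and comes back at 40. Corey–Fuchs olefination (CBr4, PPh3, CH2Cl2, 0 °C) gives (3S)-1,1-dibromo-3-methylhex-1-en-5-yne F2. Trans-selective Negishi monomethylation (MeZnCl, PdCl2(DPEphos) 3 mol%, THF, 0 °C) replaces only the bromine trans to the alkyl chain and gives (4S,5Z)-6-bromo-4-methylhept-5-en-1-yne F3. Stille coupling of F3 with 39 (Pd2(dba)3, P(2-furyl)3, NMP, 50 °C) then gives 40.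

3. Step 25 (hydroboration/Suzuki union). The borane may attack the lactone or the conjugated diene of 40, and the lactone sees aqueous base. The fallback sets out from 31 (with 39 and 27) and comes back at 42. Boron is put on before the lactone and diene are present: 31 with pinacolborane and Cp2Zr(H)Cl (5 mol%) in CH2Cl2 at rt gives 2-[(1E,4S,5Z)-6-iodo-4-methylhepta-1,5-dien-1-yl]-4,4,5,5-tetramethyl-1,3,2-dioxaborolane F4. Stille coupling of F4 with 39 under the step 24 conditions (the boronate is a spectator) gives (5S,6R)-6-[(1E,3Z,5S,7E)-3,5-dimethyl-8-(4,4,5,5-tetramethyl-1,3,2-dioxaborolan-2-yl)octa-1,3,7-trien-1-yl]-5-methyl-5,6-dihydro-2H-pyran-2-one F5. Suzuki coupling of F5 with 27 (Pd(PPh3)4, TlOEt, THF–H2O, rt) gives 42.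

## Further compounds

F1 | step 14 | (aR)-(5-{[tert-butyl(dimethyl)silyl]oxy}penta-2,3-dien-2-yl)indium iodide methanesulfonate | CC([In](I)OS(C)(=O)=O)=[C@@]=CCO[Si](C)(C)C(C)(C)C
F2 | step 19 | (3S)-1,1-dibromo-3-methylhex-1-en-5-yne | BrC(Br)=C[C@@H](C)CC#C
F3 | step 19 | (4S,5Z)-6-bromo-4-methylhept-5-en-1-yne | CC(=C/[C@@H](C)CC#C)/Br
F4 | step 25 | 2-[(1E,4S,5Z)-6-iodo-4-methylhepta-1,5-dien-1-yl]-4,4,5,5-tetramethyl-1,3,2-dioxaborolane | CC(=C/[C@@H](C)C/C=C/B1OC(C)(C)C(C)(C)O1)/I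
F5 | step 25 | (5S,6R)-6-[(1E,3Z,5S,7E)-3,5-dimethyl-8-(4,4,5,5-tetramethyl-1,3,2-dioxaborolan-2-yl)octa-1,3,7-trien-1-yl]-5-methyl-5,6-dihydro-2H-pyran-2-one | CC(=C/[C@@H](C)C/C=C/B1OC(C)(C)C(C)(C)O1)/C=C/[C@H]1OC(=O)C=C[C@@H]1C
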